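**Retrosynthetic overview**

1. The target is reached by hydrogenolysis of the two O-benzyl groups of its 5,7-dibenzyl ether; ring A comes ready-made from 2,4,6-trihydroxyacetophenone.
2. Key disconnection: C3–C1' and O1–C2. An o-hydroxyaryl enaminone (ring A plus C4–C3–C2) is joined to 2,4,4,6-tetramethoxycyclohexa-2,5-dienone, which carries ring B in dearomatised form.
3. Feature used: in ring B, C1' lies between the 2'- and 6'-OMe carbons, the 3'-OH is para to the 6'-OMe, and C5' is the only CH. A nucleophile bonding to a free β-carbon of a 2,6-dimethoxy-p-quinone 4-monoketal leaves exactly this pattern (carbonyl O becomes 3'-OH, the surviving ketal OMe becomes 6'-OMe).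
4. The dienone comes from 2,4,6-trimethoxybenzaldehyde (Dakin oxidation, oxidative ketalisation); the enaminone from 2,4,6-trihydroxyacetophenone (dibenzylation, amide acetal condensation).
5. Ring order: ring A is bought; ring C is closed and ring B aromatised together in step 5.

Key step: step 5

Assumption: the target has no stereocentre, so no configuration has to be set; the only geometric element, the E double bond of the enaminone, is consumed in the key step.

**Route**

Step 1
Reactants: 1 2,4,6-trimethoxybenzaldehyde
Product: 3 2,4,6-trimethoxyphenol, via 2,4,6-trimethoxyphenyl formate 2 (not isolated)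
Conditions: 30% aq. H2O2, cat. H2SO4, MeOH, rt
Reagents that add atoms: hydrogen peroxide, OO
Why: Acid-catalysed Dakin (Baeyer–Villiger-type) oxidation; the hydroperoxide adduct of the aldehyde rearranges with migration of the very electron-rich aryl group to formate 2, which the acidic methanol transesterifies in the same flask.

Step 2
Reactants: 3 2,4,6-trimethoxyphenol
Product: 4 2,4,4,6-tetramethoxycyclohexa-2,5-dien-1-one
Conditions: PhI(OAc)2 (1.1 equiv), MeOH, 0 °C; used promptly
Reagents that add atoms: methanol, CO
Why: Oxidative dearomatisation of a 4-alkoxyphenol with a hypervalent (trivalent) iodine oxidant; the aryloxy-iodane loses iodobenzene and methanol is captured at the para carbon, which already bears OMe, giving the dimethyl ketal, the normal course for p-methoxyphenols.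

Step 3
Reactants: 5 1-(2,4,6-trihydroxyphenyl)ethan-1-one (dried monohydrate); 6 benzyl bromide
Product: 7 1-[2,4-bis(benzyloxy)-6-hydroxyphenyl]ethan-1-one
Conditions: BnBr (2.1 equiv), K2CO3 (2.2 equiv), DMF, rt
Reagents that add atoms: benzyl bromide (6), BrCc1ccccc1
Why: Williamson ether synthesis; the 4-OH and one 2-OH are alkylated, while the last ortho hydroxyl is held in a hydrogen bond to the ketone and should stay free with two equivalents of halide at room temperature.

Step 4
Reactants: 7 1-[2,4-bis(benzyloxy)-6-hydroxyphenyl]ethan-1-one; 8 N,N-dimethylformamide dimethyl acetal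
Product: 9 (E)-1-[2,4-bis(benzyloxy)-6-hydroxyphenyl]-3-(dimethylamino)prop-2-en-1-one
Conditions: DMF dimethyl acetal (3 equiv), toluene, 95 °C
Reagents that add atoms: N,N-dimethylformamide dimethyl acetal (8), COC(OC)N(C)C
Why: Aminomethylenation of a methyl ketone with an amide acetal; the enol attacks the methoxy-iminium ion formed from 8 and loss of two molecules of methanol gives the conjugated enaminone as the E isomer, which keeps the amino and aroyl groups trans.

Step 5
Reactants: 9 (E)-1-[2,4-bis(benzyloxy)-6-hydroxyphenyl]-3-(dimethylamino)prop-2-en-1-one; 4 2,4,4,6-tetramethoxycyclohexa-2,5-dien-1-one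
Product: 12 5,7-bis(benzyloxy)-3-(3-hydroxy-2,4,6-trimethoxyphenyl)-4H-chromen-4-one, via aminochromanone adduct 10 (not isolated), via dienol ketal 11 (not isolated)
Conditions: 4 (1.5 equiv), dry HFIP, rt to 45 °C; evaporate; then BF3·OEt2 (20 mol%), CH2Cl2, 0 °C
Reagents that add atoms: none
Why: Proposed new method: hydrogen bonding from HFIP polarises the dienone carbonyl of 4, so that the electron-rich α-carbon of the enaminone adds in Michael fashion to an unsubstituted β-carbon of the dienone (new C3–C1' bond) and leaves an iminium ion that the ortho phenol captures in a 6-exo-trig closure (new O1–C2 bond, ring C) to give aminal 10. Loss of dimethylamine from 10 gives chromone 11, and the acid added after evaporation ionises the allylic ketal of 11, so that loss of methanol and of the C1' proton aromatises ring B, the former dienone carbonyl becoming the 3'-OH and the remaining ketal methoxy the 6'-OMe. The closest known reactions are the domino C3-functionalisation–cyclisation of o-hydroxyaryl enaminones with carbon electrophiles to 3-substituted chromones, the Nenitzescu-type addition of enaminones to quinones, and the Michael addition–aromatisation of carbon nucleophiles to quinone monoketals; their combination on an α,α'-dimethoxy dienone is untested. No stereocentre remains in 12, since the one formed at C1' is erased on aromatisation. The step needs C–C bond formation at the dienone β-carbon to outrun both C-protonation of the enaminone (which would close to the 3-unsubstituted chromone) and ionisation of the ketal; this is served by keeping strong acid out of the first stage, while the regiochemistry is fixed by 4 itself, whose two α-carbons carry methoxy groups and whose two β-carbons are equivalent by symmetry.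

Step 6
Reactants: 12 5,7-bis(benzyloxy)-3-(3-hydroxy-2,4,6-trimethoxyphenyl)-4H-chromen-4-one
Product: 13 5,7-dihydroxy-3-(3-hydroxy-2,4,6-trimethoxyphenyl)-4H-chromen-4-one
Conditions: H2 (1 atm), 10% Pd/C (zerovalent palladium on carbon), EtOAc–MeOH, rt
Reagents that add atoms: none
Why: Hydrogenolysis of aryl benzyl ethers; the methyl ethers are inert and the C2–C3 double bond, shielded by the 2',6'-dimethoxyaryl group, should survive if the reaction is stopped once debenzylation is complete.

**Compound list**

1 | 2,4,6-trimethoxybenzaldehyde | COc1cc(OC)c(C=O)c(OC)c1 | starting material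
2 | 2,4,6-trimethoxyphenyl formate | COc1cc(OC)c(OC=O)c(OC)c1 | intermediate (not isolated)
3 | 2,4,6-trimethoxyphenol | COc1cc(OC)c(O)c(OC)c1 | intermediate
4 | 2,4,4,6-tetramethoxycyclohexa-2,5-dien-1-one | COC1=CC(OC)(OC)C=C(OC)C1=O | intermediate
5 | 1-(2,4,6-trihydroxyphenyl)ethan-1-one (2,4,6-trihydroxyacetophenone) | CC(=O)c1c(O)cc(O)cc1O | starting material
6 | benzyl bromide | BrCc1ccccc1 | starting material
7 | 1-[2,4-bis(benzyloxy)-6-hydroxyphenyl]ethan-1-one | CC(=O)c1c(O)cc(OCc2ccccc2)cc1OCc1ccccc1 | intermediate
8 | N,N-dimethylformamide dimethyl acetal | COC(OC)N(C)C | starting material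
9 | (E)-1-[2,4-bis(benzyloxy)-6-hydroxyphenyl]-3-(dimethylamino)prop-2-en-1-one | CN(C)/C=C/C(=O)c1c(O)cc(OCc2ccccc2)cc1OCc1ccccc1 | intermediate
10 | 5,7-bis(benzyloxy)-2-(dimethylamino)-3-(3-hydroxy-2,4,6,6-tetramethoxycyclohexa-2,4-dien-1-yl)chroman-4-one (mixture of stereoisomers, drawn as the dienol tautomer without configuration) | CN(C)C1Oc2cc(OCc3ccccc3)cc(OCc3ccccc3)c2C(=O)C1C4C(OC)=C(O)C(OC)=CC4(OC)OC | intermediate (not isolated)
11 | 5,7-bis(benzyloxy)-3-(3-hydroxy-2,4,6,6-tetramethoxycyclohexa-2,4-dien-1-yl)-4H-chromen-4-one (racemic, drawn as the dienol tautomer) | COC1=CC(OC)(OC)C(c2coc3cc(OCc4ccccc4)cc(OCc4ccccc4)c3c2=O)C(OC)=C1O | intermediate (not isolated)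
12 | 5,7-bis(benzyloxy)-3-(3-hydroxy-2,4,6-trimethoxyphenyl)-4H-chromen-4-one | COc1cc(OC)c(-c2coc3cc(OCc4ccccc4)cc(OCc4ccccc4)c3c2=O)c(OC)c1O | intermediate
13 | 5,7-dihydroxy-3-(3-hydroxy-2,4,6-trimethoxyphenyl)-4H-chromen-4-one | COc1cc(OC)c(-c2coc3cc(O)cc(O)c3c2=O)c(OC)c1O | target

**Step count**

Total steps: 6. Longest linear sequence: 4 steps (1 → 3 → 4 → 12 → 13, or equally 5 → 7 → 9 → 12 → 13).

**Steps most likely to fail**

Step 5. The dienone β-carbon is deactivated by the adjacent methoxy group and crowded by the ketal carbon, so conjugate addition may be too slow. The enaminone would then be lost by proton-induced cyclisation to the 3-unsubstituted chromone, or the ketal of 4 would ionise and be lost by hydrolysis or by attack at methoxy-bearing carbons. The fallback is the known iodochromone cross-coupling route and sets out from 9 and 3.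
- From 9, iodine in chloroform at room temperature should give 5,7-bis(benzyloxy)-3-iodo-4H-chromen-4-one F1 by iodocyclisation.
- Separately, 3 is benzylated (benzyl bromide 6, K2CO3, DMF) to 2-(benzyloxy)-1,3,5-trimethoxybenzene F2.
- F2 is brominated with N-bromosuccinimide in acetonitrile at 0 °C at one of its two equivalent free positions to give 2-(benzyloxy)-4-bromo-1,3,5-trimethoxybenzene F3.
- F3 is converted by bromine–lithium exchange (n-BuLi, THF, −78 °C), B(OMe)3 and aqueous work-up into [3-(benzyloxy)-2,4,6-trimethoxyphenyl]boronic acid F4, which is used at once because it is prone to protodeboronation.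
- Suzuki–Miyaura coupling of F1 with F4 (Pd(OAc)2 as divalent palladium precatalyst, SPhos, K3PO4, toluene–water, 60 °C) should give 5,7-bis(benzyloxy)-3-[3-(benzyloxy)-2,4,6-trimethoxyphenyl]-4H-chromen-4-one F5.
- Hydrogenolysis of F5 under the conditions of step 6 removes all three benzyl groups, so the fallback comes back to the route at 13.

Step 3. Discrimination between the three hydroxyl groups may be incomplete, giving mono-, di- and tribenzyl ethers side by side, with some C-benzylation of the ring. The fallback sets out from 5 and makes the selection by cleavage instead of alkylation. Exhaustive benzylation (excess benzyl bromide 6, K2CO3, DMF, 80 °C) gives 1-[2,4,6-tris(benzyloxy)phenyl]ethan-1-one F6. One equivalent of BCl3 in CH2Cl2 at −78 °C then removes a single ortho benzyl group through chelation to the ketone. The fallback comes back to the route at 7.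

Step 6. Hydrogen may also add to the C2–C3 double bond of the pyranone once the benzyl groups are gone, giving the isoflavanone. The fallback sets out from 12 and cleaves the benzyl ethers without hydrogen: BCl3 with pentamethylbenzene as cation scavenger in CH2Cl2 at −78 °C, which leaves methyl ethers and the enone untouched. It comes back to the route at 13 and makes no compound beyond those of the route (F0).

**Further compounds**

F1 | step 5 | 5,7-bis(benzyloxy)-3-iodo-4H-chromen-4-one | O=c1c(I)coc2cc(OCc3ccccc3)cc(OCc3ccccc3)c12
F2 | step 5 | 2-(benzyloxy)-1,3,5-trimethoxybenzene | COc1cc(OC)c(OCc2ccccc2)c(OC)c1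
F3 | step 5 | 2-(benzyloxy)-4-bromo-1,3,5-trimethoxybenzene | COc1cc(OC)c(OCc2ccccc2)c(OC)c1Br
F4 | step 5 | [3-(benzyloxy)-2,4,6-trimethoxyphenyl]boronic acid | COc1cc(OC)c(OCc2ccccc2)c(OC)c1B(O)O
F5 | step 5 | 5,7-bis(benzyloxy)-3-[3-(benzyloxy)-2,4,6-trimethoxyphenyl]-4H-chromen-4-one | COc1cc(OC)c(OCc2ccccc2)c(OC)c1-c1coc2cc(OCc3ccccc3)cc(OCc3ccccc3)c2c1=O
F6 | step 3 | 1-[2,4,6-tris(benzyloxy)phenyl]ethan-1-one | CC(=O)c1c(OCc2ccccc2)cc(OCc2ccccc2)cc1OCc1ccccc1
F0 | step 6 | none | none
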